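## Structural features

The target is built from two rings joined by one methylene carbon: ring A, a fully substituted, dearomatised acylphloroglucinol (an enolised 2-acylcyclohexane-1,3,5-trione), and ring B, a cyclopentane. Ring A carries an isobutyryl group, the linking CH2, and one quaternary stereocentre bearing a methyl and a prenyl group. Ring B carries three contiguous stereocentres: a tertiary carbinol carbon (methyl, hydroxyl), the methine holding the linking CH2 (cis to the hydroxyl), and the methine holding the isopropenyl group (trans to the CH2). The ring A stereocentre lies four bonds from the nearest ring B stereocentre, so no relay of stereochemical information between the rings can be counted on. The fragile groups are these: the tertiary alcohol lies cis to a CH2 that leads to an enol (or phenol) oxygen, so acid can close a six-membered cyclic ether or dehydrate it; the isopropenyl and prenyl alkenes rule out hydrogenation and strong acid; the enolised triketone is acidic and chelating, and its aromatic precursor is easily oxidised. The real difficulty is twofold: the relative configuration of three adjacent centres on a cyclopentane, one of them fully substituted, and absolute control at the isolated quaternary centre of ring A. The key step exploits the fact that the five ring B carbons, the linking CH2, the carbinol methyl and the isopropenyl group together form the ten-carbon skeleton of linalool. C1 is the linking CH2, C3 is the carbinol carbon with its stereocentre already present, and a bond from C2 to C6 closes ring B while C7 and C8 become the isopropenyl group.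

## Logic of the disconnections

**16 to 14 and 15.** The bond between the quaternary ring A carbon and the CH2 of its prenyl group is cut. It is the only bond whose removal lets ring A become aromatic, which erases the isolated stereocentre and replaces a sensitive enolised triketone by a stable arene. The gain is that all earlier steps run on a flat, robust ring A. The demand on the forward step is heavy. Alkylation must occur at carbon and not at oxygen, at the methyl-bearing carbon and not at the carbon that carries the ring B side chain, and at the unsubstituted end of the prenyl unit. It must also occur on one face only, under catalyst control, because ring B is too far away to direct it.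

**14 to 12.** Three phenolic O–H bonds are exchanged for acetal ethers. The phenols must be masked because an alkylzinc and a palladium catalyst are used to assemble 12, and small chelating acetals add little bulk beside the coupling site. The gain is a neutral, non-acidic coupling partner. The demand is removal without protic acid, since the tertiary alcohol of 12 lies cis to the benzylic CH2 and would close onto a phenol oxygen or eliminate once ionised.

**12 to 3 and 8.** Two bonds are cut: the bond from the aromatic carbon to the linking CH2, and the ring B bond between the CH2-bearing carbon and the isopropenyl-bearing carbon. This removes ring B and two of its three stereocentres at once. What remains is an open-chain C10 allylic chloride whose only stereocentre is the carbinol carbon, and a fully substituted aryl bromide. The demand is threefold. An allylmetal made from 3 must add across its own vinyl group with control of two new centres relative to the carbinol. The primary organometallic so formed must be coupled with 8 in the same flask. Neither the aryl ketone nor the acetals of 8 may be attacked.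

**3 to 2 to 1.** The C–Cl bond of 3 is traced to the primary allylic C–O bond of 2, and that to an allylic C–H bond of 1. Compound 1 is commercial as the (R) enantiomer and already holds all ten carbons and the carbinol centre. The demand is oxidation of the E-methyl group of the trisubstituted alkene only, and chlorination of the primary allylic alcohol beside the tertiary one without allylic shift.

**8 to 7 to 6 to 4 and 5.** The C–Br bond, the three acetal C–O bonds and the aryl–acyl bond are cut in turn. Compound 4 already carries the ring methyl group, so an unselective C-methylation is avoided. Its two free ring positions are equivalent, so the acylation poses no regiochemical question and leaves a single ring C–H for bromination. The demand is complete etherification of three hindered, partly hydrogen-bonded phenols and a bromination mild enough for the acetals.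

## Other disconnections considered

**Alternative 1:** The cut removes the linking CH2 itself: the bond from ring A to CH2, the bond from CH2 to ring B, and a C–O bond to the carbinol carbon. In the forward sense the preformed chiral trione A2 condenses with formaldehyde A4 (Knoevenagel). The resulting 2-methylene-1,3-dione adds as an oxadiene to the trisubstituted alkene of the chiral-pool cyclopentene A3 (inverse-demand hetero-Diels–Alder), giving the cis-fused dihydropyran A1 or its regioisomer through the other ring oxygen. Both regioisomers would converge once the ether is opened.
- In favour: ring A needs no protecting groups and no organometallic, and three bonds form in one operation.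
- In favour: oxygen goes to the more substituted alkene carbon, and oxygen and CH2 are necessarily cis because the addition is suprafacial. Approach anti to the allylic side chain of A3 would place that chain trans to the CH2.
- Equal or better: the relative configuration of ring B is set kinetically by the substrate, whereas the chosen plan relies on equilibration. The ring A quaternary centre is also handled early, on the small compound A2.
- Against: A1 is the cyclic ether, not the free carbinol. Opening a vinylogous ester C–O bond at a tertiary carbon must compete with the very recyclisation that makes the carbinol fragile.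
- Against: the isopropenyl group has to be carried masked as a silyloxypropyl group, because a 1,1-disubstituted alkene would compete as the two-electron partner. Unmasking adds steps.
- Against: the reactive methylene-dione can be intercepted by a second molecule of A2, and A3 needs several steps of its own.
- Comparison: on structure, this cut suits pyran-fused relatives better than the open carbinol wanted here. On mechanism, it offers pericyclic substrate control against chelation plus thermodynamic control. On step economy, the ether opening, the unmasking and the preparation of A2 and A3 make it clearly longer than the chosen route, which also takes the absolute configuration of ring B directly from 1.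

**Alternative 2:** Ring A is built, not dearomatised. The cuts are the bond from the ring carbon bearing the linking CH2 to the enol carbon beside the quaternary centre, and the bond from the acyl-bearing ring carbon to the ring carbonyl. In the forward sense the 1,3-dianion of the ring B diketone A6 is acylated at its terminal carbon by the enantiopure malonyl half-ester chloride A7. The central carbon then closes on the ester (Dieckmann-type Claisen condensation) to give A5, the triethylsilyl ether of the target.
- Better in principle: the ring A stereocentre arrives ready-made in A7, so no late catalyst-controlled dearomatisation is needed.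
- In favour: no phenol protection and no oxidisable aromatic intermediates.
- Against: both carbonyls of A7 flank a quaternary carbon and are hindered.
- Against: the configuration of ring A is only as good as the regiochemistry of the two acylations. If the central dianion carbon takes the acid chloride and the terminal carbon the ester, the epimer at the quaternary centre results.
- Against: O-acylation and retro-Claisen cleavage of the non-enolisable keto ester are open under the basic conditions.
- Against: ring B must still be made with all three stereocentres, extended by the diketone chain of A6, and protected at the carbinol.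
- Comparison: on structure, it solves the ring A centre but leaves ring B unsolved. On mechanism, charge-controlled acylations of an ambident dianion are less predictable than an ene reaction followed by cross-coupling. On step economy, A6 and A7 each need several steps and a desilylation follows, so it is longer than the chosen route.

**Alternative 3:** Ring B is cut at the bond from its ring carbon to the isopropenyl group and at the bond from the neighbouring ring carbon to the linking CH2. The carbinol methyl is left for a later addition to a ketone. In the forward sense a copper catalyst with a chiral ligand adds isopropenylmagnesium bromide A11 to cyclopent-2-enone A10. The magnesium enolate is then alkylated by the ring A benzylic bromide A9 to give the trans ketone A8. A methyl nucleophile added to the ring ketone would then lead to 12.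
- Better: the trans relationship of the two ring B methines arises kinetically, by alkylation anti to the new substituent, and does not depend on equilibration.
- Equal: the route joins the chosen one at 12, so the endgame is shared.
- In favour: A10 is inexpensive.
- Against: the absolute configuration must be created by asymmetric conjugate addition of an alkenyl Grignard reagent to a small, flat five-membered enone, a demanding case. The chosen plan buys it with 1.
- Against: the magnesium enolate is a sluggish nucleophile, and proton exchange in the enolate opens the way to polyalkylation.
- Against: A9 is a hexasubstituted, electron-rich benzylic bromide that is prone to ionisation, contains a ketone, and costs extra steps beyond 8.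
- Against: the carbinol centre must be set in a separate addition. It has to come anti to the neighbouring benzyl-type group, discriminate the ring ketone from the aryl ketone, and avoid enolisation.
- Comparison: on structure, two ring B centres are set in the key step and the third later, whereas the chosen plan starts from the carbinol centre and sets the other two against it. On mechanism, it offers kinetic anti-alkylation against chelation plus thermodynamic control. On step economy, the longest sequence is about three steps longer.

Key step: step 6

Remark: ring A of the target is an enolised triketone. The tautomer of the target SMILES is used throughout, and the other enol forms are the same compound.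

Remark: the carbinol carbon of (R)-linalool becomes the ring B carbinol carbon with the same spatial arrangement and the same descriptor (R), so the commercial (R)-(−) enantiomer is the required one. High enantiomeric purity of that material is assumed.

## Route

Step 1
Reactants: 1 (R)-(−)-linalool, (3R)-3,7-dimethylocta-1,6-dien-3-ol
Product: 2 (2E,6R)-2,6-dimethylocta-2,7-diene-1,6-diol
Conditions: SeO2 (0.3 equiv), t-BuOOH (2 equiv), salicylic acid (cat.), CH2Cl2, rt
Reagents that add atoms: tert-butyl hydroperoxide, CC(C)(C)OO (terminal oxidant; the oxygen is delivered through selenium dioxide, O=[Se]=O)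
Why: Catalytic SeO2 with t-BuOOH (Sharpless allylic oxidation: ene reaction, then [2,3]-sigmatropic shift) attacks the more substituted end of the trisubstituted alkene and oxidises its E-methyl group; the vinyl group has no allylic hydrogen and the carbinol centre is not involved.

Step 2
Reactants: 2 (2E,6R)-2,6-dimethylocta-2,7-diene-1,6-diol
Product: 3 (3R,6E)-8-chloro-3,7-dimethylocta-1,6-dien-3-ol
Conditions: NCS (1.1 equiv), Me2S, CH2Cl2, −20 → 0 °C
Reagents that add atoms: N-chlorosuccinimide, O=C1CCC(=O)N1Cl
Why: Corey–Kim chlorination: the chlorosulfonium salt activates the unhindered primary allylic hydroxyl, which chloride displaces in an SN2 step without allylic shift; the tertiary alcohol is too hindered to react and the E geometry is kept.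

Step 3
Reactants: 4 2-methylbenzene-1,3,5-triol (2-methylphloroglucinol); 5 2-methylpropanoyl chloride (isobutyryl chloride)
Product: 6 1-(2,4,6-trihydroxy-3-methylphenyl)-2-methylpropan-1-one
Conditions: AlCl3 (3.5 equiv), PhNO2, rt → 60 °C; aq. HCl
Reagents that add atoms: none
Why: Friedel–Crafts acylation of a highly activated arene; the two free ring positions of 4 are equivalent, and the first acyl group deactivates the ring against a second acylation.

Step 4
Reactants: 6 1-(2,4,6-trihydroxy-3-methylphenyl)-2-methylpropan-1-one
Product: 7 1-[2,4,6-tris(methoxymethoxy)-3-methylphenyl]-2-methylpropan-1-one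
Conditions: NaH (3.6 equiv), MOMCl (3.6 equiv), THF–DMF, 0 °C → rt
Reagents that add atoms: chloromethyl methyl ether, COCCl
Why: Williamson-type O-alkylation with a hard chloromethyl ether; NaH breaks the hydrogen bonds of the two hydroxyls next to the ketone so that all three phenols are etherified, and oxygen, not ring carbon, is alkylated.

Step 5
Reactants: 7 1-[2,4,6-tris(methoxymethoxy)-3-methylphenyl]-2-methylpropan-1-one
Product: 8 1-[3-bromo-2,4,6-tris(methoxymethoxy)-5-methylphenyl]-2-methylpropan-1-one
Conditions: NBS (1.05 equiv), MeCN, 0 °C → rt
Reagents that add atoms: N-bromosuccinimide, O=C1CCC(=O)N1Br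
Why: Electrophilic aromatic bromination at the only unsubstituted ring carbon, which is activated by two ortho and one para alkoxy groups; the medium stays non-acidic, so the acetal ethers survive, and the ketone is not brominated under these conditions.

Step 6
Reactants: 3 (3R,6E)-8-chloro-3,7-dimethylocta-1,6-dien-3-ol; 8 1-[3-bromo-2,4,6-tris(methoxymethoxy)-5-methylphenyl]-2-methylpropan-1-one
Product: 12 1-[3-{[(1S,2R,5R)-2-hydroxy-2-methyl-5-(prop-1-en-2-yl)cyclopentyl]methyl}-2,4,6-tris(methoxymethoxy)-5-methylphenyl]-2-methylpropan-1-one, via allylmagnesium chloride alkoxide 9 (not isolated), via cyclised alkylmagnesium chelate 10 (not isolated), via alkylzinc chloride 11 (not isolated)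
Conditions: 3 (1.5 equiv), MeMgCl (1.0 equiv per 3), THF, −78 °C; added to activated Mg powder, THF, −65 °C → rt; 65 °C, then 110 °C (sealed); decant from Mg; ZnCl2 (THF), 0 °C → rt; 8, Pd(OAc)2 (5 mol %), SPhos (10 mol %), THF–NMP, 60 °C; aq. NH4Cl
Reagents that add atoms: none
Why: MeMgCl turns the hydroxyl of 3 into a chloromagnesium alkoxide, and magnesium inserts into the allylic C–Cl bond at low temperature, where Wurtz coupling is slow, to give 9. On warming, the 2-methylallyl magnesium unit adds across the neighbouring vinyl group through a six-centre magnesium-ene transition state: C6 bonds to the internal vinyl carbon C2, magnesium passes to C1 and the allyl double bond shifts to C7=C8, so ring B closes in the 5-exo-trig mode and the isopropenyl group appears; the closest known reaction types are the intramolecular magnesium-ene cyclisation of 2,7-dienylmagnesium halides and the alkoxide-directed allylmagnesiation of allylic alcohols. The centre at C2 is controlled by the alkoxide on C3, which binds magnesium and so holds the new CH2–Mg cis to oxygen in a cis-fused five-membered chelate. The centre at C6 is controlled thermodynamically: kinetic closure favours isopropenyl cis to CH2–Mg, but the ene reaction is reversible on heating and the mixture should drain into chelate 10, in which the CH2–Mg group is trans to both the isopropenyl and the methyl group. The (R) carbinol centre is not touched and fixes the absolute configuration. ZnCl2 then gives alkylzinc 11, which neither adds to the hindered aryl ketone of 8 nor attacks its acetals, and zerovalent palladium formed from Pd(OAc)2 and SPhos couples it with the doubly ortho-substituted bromide (Negishi coupling), the bulky biarylphosphine favouring reductive elimination over β-hydride elimination. The step therefore needs diastereoselectivity at two centres, secured by chelation and reversibility, and chemoselectivity for C–Br over C=O, secured by the transmetalation to zinc before 8 is added.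

Step 7
Reactants: 12 1-[3-{[(1S,2R,5R)-2-hydroxy-2-methyl-5-(prop-1-en-2-yl)cyclopentyl]methyl}-2,4,6-tris(methoxymethoxy)-5-methylphenyl]-2-methylpropan-1-one
Product: 14 1-[3-{[(1S,2R,5R)-2-hydroxy-2-methyl-5-(prop-1-en-2-yl)cyclopentyl]methyl}-2,4,6-trihydroxy-5-methylphenyl]-2-methylpropan-1-one, via tetrakis(trimethylsilyl) ether 13 (not isolated)
Conditions: TMSOTf (6 equiv), 2,2′-bipyridyl (9 equiv), CH2Cl2, 0 °C → rt; then H2O–MeOH, rt
Reagents that add atoms: none
Why: Silyl triflate–bipyridyl cleavage of aromatic methoxymethyl ethers: electrophilic silicon, buffered by the pyridine base, exchanges each aryl acetal for an aryl silyl ether without a Brønsted acid, and the tertiary carbinol is silylated in the same flask, which shields it from ionisation; water and methanol then hydrolyse all four silyl ethers of 13 in the weakly acidic bipyridinium triflate buffer by attack at silicon, leaving the C–O bond of the carbinol and both alkenes untouched.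

Step 8
Reactants: 14 1-[3-{[(1S,2R,5R)-2-hydroxy-2-methyl-5-(prop-1-en-2-yl)cyclopentyl]methyl}-2,4,6-trihydroxy-5-methylphenyl]-2-methylpropan-1-one; 15 3-methylbut-2-en-1-yl acetate (prenyl acetate)
Product: 16 (6R)-3,5-dihydroxy-4-{[(1S,2R,5R)-2-hydroxy-2-methyl-5-(prop-1-en-2-yl)cyclopentyl]methyl}-6-methyl-6-(3-methylbut-2-en-1-yl)-2-(2-methylpropanoyl)cyclohexa-2,4-dien-1-one (target)
Conditions: Pd2(dba)3·CHCl3 (2.5 mol %), DACH-phenyl Trost ligand (7.5 mol %, using the enantiomer that gives (6R)-16), Et3N (1.1 equiv), 15 (1.05 equiv), CH2Cl2, 0 °C → rt, argon
Reagents that add atoms: none
Why: Proposed new method: zerovalent palladium ionises 15 to a 1,1-dimethylallyl palladium cation held in the chiral pocket of the ligand, the triethylammonium phenoxide of 14 attacks its unsubstituted terminus through the methyl-bearing ring carbon (the less hindered of the two nucleophilic ring carbons, O-prenyl ethers being re-ionised by the catalyst), and the ligand selects one face of the flat nucleophile, whose two flanks differ because one neighbouring oxygen is locked in a hydrogen bond to the acyl group, so that the quaternary centre is set by the catalyst and not by the distant ring B centres; the closest known reaction types are the palladium-catalysed asymmetric allylic dearomatisation of substituted naphthols and indoles (linear prenylation included) and the non-asymmetric dearomative C-prenylation of acylphloroglucinols.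

## Compound list

1 | (R)-(−)-linalool, (3R)-3,7-dimethylocta-1,6-dien-3-ol | CC(C)=CCC[C@@](C)(O)C=C | starting material
2 | (2E,6R)-2,6-dimethylocta-2,7-diene-1,6-diol | OC/C(C)=C/CC[C@@](C)(O)C=C | intermediate
3 | (3R,6E)-8-chloro-3,7-dimethylocta-1,6-dien-3-ol | ClC/C(C)=C/CC[C@@](C)(O)C=C | intermediate
4 | 2-methylbenzene-1,3,5-triol (2-methylphloroglucinol) | Cc1c(O)cc(O)cc1O | starting material
5 | 2-methylpropanoyl chloride | CC(C)C(=O)Cl | starting material
6 | 1-(2,4,6-trihydroxy-3-methylphenyl)-2-methylpropan-1-one | CC(C)C(=O)c1c(O)cc(O)c(C)c1O | intermediate
7 | 1-[2,4,6-tris(methoxymethoxy)-3-methylphenyl]-2-methylpropan-1-one | CC(C)C(=O)c1c(OCOC)cc(OCOC)c(C)c1OCOC | intermediate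
8 | 1-[3-bromo-2,4,6-tris(methoxymethoxy)-5-methylphenyl]-2-methylpropan-1-one | CC(C)C(=O)c1c(OCOC)c(C)c(OCOC)c(Br)c1OCOC | intermediate
9 | chloromagnesium alkoxide of the (E)-allylmagnesium chloride from 3, (R) carbinol centre kept | Cl[Mg]C/C(C)=C/CC[C@@](C)(O[Mg]Cl)C=C | intermediate
10 | cyclised primary alkylmagnesium chloride, chelated by the cis magnesium alkoxide, ring configuration as in 12 | C=C(C)[C@@H]1CC[C@@](C)(O[Mg]Cl)[C@H]1C[Mg]Cl | intermediate
11 | primary alkylzinc chloride from 10, ring configuration as in 12 | C=C(C)[C@@H]1CC[C@@](C)(O[Mg]Cl)[C@H]1C[Zn]Cl | intermediate
12 | 1-[3-{[(1S,2R,5R)-2-hydroxy-2-methyl-5-(prop-1-en-2-yl)cyclopentyl]methyl}-2,4,6-tris(methoxymethoxy)-5-methylphenyl]-2-methylpropan-1-one | C=C(C)[C@@H]1CC[C@@](C)(O)[C@H]1Cc1c(OCOC)c(C)c(OCOC)c(C(=O)C(C)C)c1OCOC | intermediate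
13 | tetrakis(trimethylsilyl) ether of 14 (three aryl silyl ethers and the tertiary silyl ether), ring configuration as in 12 | C=C(C)[C@@H]1CC[C@@](C)(O[Si](C)(C)C)[C@H]1Cc1c(O[Si](C)(C)C)c(C)c(O[Si](C)(C)C)c(C(=O)C(C)C)c1O[Si](C)(C)C | intermediate
14 | 1-[3-{[(1S,2R,5R)-2-hydroxy-2-methyl-5-(prop-1-en-2-yl)cyclopentyl]methyl}-2,4,6-trihydroxy-5-methylphenyl]-2-methylpropan-1-one | C=C(C)[C@@H]1CC[C@@](C)(O)[C@H]1Cc1c(O)c(C)c(O)c(C(=O)C(C)C)c1O | intermediate
15 | 3-methylbut-2-en-1-yl acetate (prenyl acetate) | CC(C)=CCOC(C)=O | starting material
16 | (6R)-3,5-dihydroxy-4-{[(1S,2R,5R)-2-hydroxy-2-methyl-5-(prop-1-en-2-yl)cyclopentyl]methyl}-6-methyl-6-(3-methylbut-2-en-1-yl)-2-(2-methylpropanoyl)cyclohexa-2,4-dien-1-one | C=C(C)[C@@H]1CC[C@@](C)(O)[C@H]1CC1=C(O)[C@@](C)(CC=C(C)C)C(=O)C(C(=O)C(C)C)=C1O | target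

## Step count and least certain steps

Total: 8 steps. Longest linear sequence: 6 steps (steps 3, 4, 5, 6, 7, 8). The ring B arm (steps 1 and 2) joins at step 6.

**Step 8 (proposed new method).** The most likely failure is insufficient facial discrimination at the methyl-bearing carbon, because the two flanks of that carbon differ only beyond the neighbouring oxygens. Competing alkylation at the other nucleophilic ring carbon or a second prenylation may add to it. The fallback uses known chemistry and sets out from 14. Classical base-mediated dearomative C-prenylation (prenyl bromide, NaOMe, MeOH, 0 °C) is not stereoselective at the new centre. It should give 16 together with its epimer at the ring A quaternary carbon, (6S)-3,5-dihydroxy-4-{[(1S,2R,5R)-2-hydroxy-2-methyl-5-(prop-1-en-2-yl)cyclopentyl]methyl}-6-methyl-6-(3-methylbut-2-en-1-yl)-2-(2-methylpropanoyl)cyclohexa-2,4-dien-1-one F1. The two are diastereomers and would be separated by preparative chromatography. The fallback comes back to the route at 16.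

**Step 6 (key step).** The most likely failure is incomplete thermal equilibration of the kinetically favoured ene adduct (isopropenyl cis to CH2–Mg) into the trans chelate, so that a mixture of ring B diastereomers enters the coupling. The second concern is protodemetalation or β-hydride elimination while a β-branched alkylzinc is coupled with a doubly ortho-substituted aryl bromide in a salt-laden medium. The fallback separates the two events and changes the coupling manifold. It sets out from 3.
- The magnesium-ene cyclisation is run as before, and the organomagnesium is quenched with 2-isopropoxy-4,4,5,5-tetramethyl-1,3,2-dioxaborolane. This gives the isolable (1R,2S,3R)-1-methyl-3-(prop-1-en-2-yl)-2-[(4,4,5,5-tetramethyl-1,3,2-dioxaborolan-2-yl)methyl]cyclopentan-1-ol F2.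
- At F2 the ring diastereomers can be separated and the configuration checked before ring A is committed.
- KHF2 in MeOH–H2O converts it into potassium trifluoro{[(1S,2R,5R)-2-hydroxy-2-methyl-5-(prop-1-en-2-yl)cyclopentyl]methyl}borate F3, which can be purified by crystallisation.
- Suzuki–Miyaura coupling of the primary alkyltrifluoroborate with 8 (Pd(OAc)2, RuPhos, K2CO3, toluene–H2O, 85 °C) comes back to the route at 12.

**Step 7.** The most likely failure is incomplete acetal exchange at three positions that are each flanked by two ortho substituents. The other concern is ionisation of the tertiary carbinol by the Lewis acid before it is silylated, followed by ring closure onto the neighbouring oxygen or loss of water. The fallback replaces the acetal ethers by fluoride-labile ones, so that no acid of any kind is needed. It sets out from 6.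
- 2-(Trimethylsilyl)ethoxymethyl chloride and NaH give 2-methyl-1-[3-methyl-2,4,6-tris{[2-(trimethylsilyl)ethoxy]methoxy}phenyl]propan-1-one F4.
- NBS in MeCN gives 1-[3-bromo-5-methyl-2,4,6-tris{[2-(trimethylsilyl)ethoxy]methoxy}phenyl]-2-methylpropan-1-one F5.
- The step 6 protocol with 3 gives 1-[3-{[(1S,2R,5R)-2-hydroxy-2-methyl-5-(prop-1-en-2-yl)cyclopentyl]methyl}-5-methyl-2,4,6-tris{[2-(trimethylsilyl)ethoxy]methoxy}phenyl]-2-methylpropan-1-one F6.
- Bu4NF in THF–DMPU at 60 °C removes the three ethers under basic, non-ionising conditions and comes back to the route at 14.

## Further compounds

F1 | step 8 | (6S)-3,5-dihydroxy-4-{[(1S,2R,5R)-2-hydroxy-2-methyl-5-(prop-1-en-2-yl)cyclopentyl]methyl}-6-methyl-6-(3-methylbut-2-en-1-yl)-2-(2-methylpropanoyl)cyclohexa-2,4-dien-1-one (epimer of 16 at the ring A quaternary carbon) | C=C(C)[C@@H]1CC[C@@](C)(O)[C@H]1CC1=C(O)[C@](C)(CC=C(C)C)C(=O)C(C(=O)C(C)C)=C1O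
F2 | step 6 | (1R,2S,3R)-1-methyl-3-(prop-1-en-2-yl)-2-[(4,4,5,5-tetramethyl-1,3,2-dioxaborolan-2-yl)methyl]cyclopentan-1-ol | C=C(C)[C@@H]1CC[C@@](C)(O)[C@H]1CB1OC(C)(C)C(C)(C)O1
F3 | step 6 | potassium trifluoro{[(1S,2R,5R)-2-hydroxy-2-methyl-5-(prop-1-en-2-yl)cyclopentyl]methyl}borate | C=C(C)[C@@H]1CC[C@@](C)(O)[C@H]1C[B-](F)(F)F.[K+]
F4 | step 7 | 2-methyl-1-[3-methyl-2,4,6-tris{[2-(trimethylsilyl)ethoxy]methoxy}phenyl]propan-1-one | CC(C)C(=O)c1c(OCOCC[Si](C)(C)C)cc(OCOCC[Si](C)(C)C)c(C)c1OCOCC[Si](C)(C)C
F5 | step 7 | 1-[3-bromo-5-methyl-2,4,6-tris{[2-(trimethylsilyl)ethoxy]methoxy}phenyl]-2-methylpropan-1-one | CC(C)C(=O)c1c(OCOCC[Si](C)(C)C)c(C)c(OCOCC[Si](C)(C)C)c(Br)c1OCOCC[Si](C)(C)C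
F6 | step 7 | 1-[3-{[(1S,2R,5R)-2-hydroxy-2-methyl-5-(prop-1-en-2-yl)cyclopentyl]methyl}-5-methyl-2,4,6-tris{[2-(trimethylsilyl)ethoxy]methoxy}phenyl]-2-methylpropan-1-one | C=C(C)[C@@H]1CC[C@@](C)(O)[C@H]1Cc1c(OCOCC[Si](C)(C)C)c(C)c(OCOCC[Si](C)(C)C)c(C(=O)C(C)C)c1OCOCC[Si](C)(C)C
A1 | alternative 1 | cis-fused cyclopenta-dihydropyran adduct with silyl-protected hydroxypropyl side chain | CC(CO[Si](C)(C)C(C)(C)C)[C@@H]1CC[C@@](C)(O2)[C@H]1CC1=C(O)[C@@](C)(CC=C(C)C)C(=O)C(C(=O)C(C)C)=C12
A2 | alternative 1 | (6R)-3,5-dihydroxy-6-methyl-6-(3-methylbut-2-en-1-yl)-2-(2-methylpropanoyl)cyclohexa-2,4-dien-1-one | C1=C(O)[C@@](C)(CC=C(C)C)C(=O)C(C(=O)C(C)C)=C1O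
A3 | alternative 1 | tert-butyldimethylsilyl ether of 2-(3-methylcyclopent-2-en-1-yl)propan-1-ol, ring configuration as in ring B | CC(CO[Si](C)(C)C(C)(C)C)[C@@H]1CCC(C)=C1
A4 | alternative 1 | formaldehyde | C=O
A5 | alternative 2 | triethylsilyl ether of the target at the tertiary carbinol | C=C(C)[C@@H]1CC[C@@](C)(O[Si](CC)(CC)CC)[C@H]1CC1=C(O)[C@@](C)(CC=C(C)C)C(=O)C(C(=O)C(C)C)=C1O
A6 | alternative 2 | 6-methyl-1-[(1S,2R,5R)-2-methyl-5-(prop-1-en-2-yl)-2-(triethylsilyloxy)cyclopentyl]heptane-3,5-dione | C=C(C)[C@@H]1CC[C@@](C)(O[Si](CC)(CC)CC)[C@H]1CCC(=O)CC(=O)C(C)C
A7 | alternative 2 | methyl (S)-2-(chlorocarbonyl)-2,5-dimethylhex-4-enoate | ClC(=O)[C@@](C)(CC=C(C)C)C(=O)OC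
A8 | alternative 3 | trans 2-(arylmethyl)-3-isopropenylcyclopentanone carrying protected ring A | C=C(C)[C@@H]1CCC(=O)[C@H]1Cc1c(OCOC)c(C)c(OCOC)c(C(=O)C(C)C)c1OCOC
A9 | alternative 3 | 1-[3-(bromomethyl)-2,4,6-tris(methoxymethoxy)-5-methylphenyl]-2-methylpropan-1-one | CC(C)C(=O)c1c(OCOC)c(C)c(OCOC)c(CBr)c1OCOC
A10 | alternative 3 | cyclopent-2-enone | O=C1CCC=C1
A11 | alternative 3 | isopropenylmagnesium bromide | C=C(C)[Mg]Br
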